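The runs were computed from invented constants, and the scatter is random.

How much target will the north run hold at 94 min, when the south run, on the same charge, was last read at 47 min and stood at 56.2 mM? You need one thing beyond that reading: how much the flask still has to add.

| flask | starting material | free catalyst | time |
|---|---|---|---|
| south | 120 mM | 2.40 mM |  |
| east | 120 mM | 4.80 mM |  |
| west | 60.0 mM | 2.40 mM |  |
| north | 120 mM | 2.40 mM | 94 min |

- south run (time / min: [target] / mM): 1.9: 5.4; 3.6: 9.6; 6.8: 17.1; 13: 31.7; 25: 46.4; 47: 56.2
- east run (time / min: [target] / mM): 1.9: 10.8; 3.6: 19.5; 6.8: 33.3; 13: 51.7; 25: 67.9; 47: 71.6
- west run (time / min: [target] / mM): 1.9: 4.2; 3.6: 8.4; 6.8: 14.5; 13: 23.0; 25: 34.4; 47: 39.4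

(standard deviation of a reading: 0.6 mM)

1. the power of [starting material] that the first rate follows, about the charge of the south run; measure it at two percent of starting material made into target (one fixed amount of target, the same in the runs compared)
2. the power of [free catalyst] that the first rate follows, about the charge of the south run; measure it at two percent of starting material made into target
3. target in the north run at 94 min, as a share of the starting material charged

- Overall: starting material -> target, with free catalyst as catalyst.
- Constant volume, constant temperature.
- A reading of a species includes what of it is bound.
- An order is taken over about fifteen percent of the charge, up and down.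

Take the time scales from the shortest up. On the first rung, the early minutes, target climbs steadily. By my own rough reading, the east run at its first reading holds 10.8 mM against 5.4 mM in the south run, twice the target on twice the catalyst, an order near 1.00. At the third reading the west run holds 0.848 of the south run's target, an order in starting material near 0.238, which is coarse, since it spans a whole halving of the charge.

The second rung is the crossing, where the climb hands over to a fade. The south run gains 1.22 mM min⁻¹ between 13 min and 25 min, then 0.445 mM min⁻¹ up to 47 min. Those two rates give 16.8 min, the fading time, the time in which a run's late rate falls by a factor e.

The third rung is the wait. The north run goes on for 47.0 min past that last reading, which is longer than the fading time, namely 2.80 of them. The late rate at 47 min comes to 0.231 mM min⁻¹, so the tail is 3.65 mM, and I commit to 49.9%.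

The forecast gives 0.25, 1 and 51%, higher than my figure, on these grounds: “South at 47 min runs at about 0.25 mM/min and is fading with a time constant of about 18 min”.

The flask gives 0.22, 0.98 and 47.3%, and the forecast stands within its margins.

    2 free catalyst ⇌ catalyst dimer, settled at all times (301.0 M⁻¹)
    free catalyst + starting material → target + free catalyst (71.40 M⁻¹ min⁻¹)
    free catalyst + starting material ⇌ idle catalyst-substrate complex, settled at all times (46.60 M⁻¹)
    2 starting material → homo dimer (0.5238 M⁻¹ min⁻¹)

The north run ends at 56.8 mM, and the south run's last reading of 56.2 mM has a standard deviation of 0.6 mM, so the tail can't be measured by subtracting that one reading; my 49.9% stands 2.6 percentage points above the flask's value. The homo dimer step by itself gives the starting material a first half-life of 7.95 min at the charge, shorter than the fading time. Take 8.40 min for the east run, half the fading time, and let it approach its last reading, 59.7% of its charge: quarter to half should take 10.7 min, and the east run took 11.0 min.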